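The readings were computed on assumed constants.

The reaction is slow: in the zeta run, the target reached 4.5 % of the starting material charged after 3.00 h. You now want the new flask over 30 h.

| setting | zeta | flask |
|---|---|---|
| starting material | 5 mM | 10 mM |
| partner | 3 equiv | 3.00 equiv |
| remark | run made earlier |  |
| time |  | 30 h |

zeta run (percent of the starting material charged)

| time / h | target / % |
|---|---|
| 0.417 | 0.3 |
| 0.833 | 1.7 |
| 1.33 | 2.3 |
| 1.50 | 2.4 |
| 2.00 | 2.8 |
| 2.50 | 3.7 |
| 3.00 | 4.5 |

(standard deviation of a reading: 0.3 percentage points)

- amount of target in percent of the starting material charged, at 3.0 h, 10 h, 20 h and 30 h



Here is the puzzle. The new flask raises both [starting material] and [partner] by a factor of 2.00. If the step is first order in each, the target forms 4.00 times as fast in mM per hour, yet I expect the percent curve to climb just 2.00 times as fast. Both statements hold, and this is why. Percent means dividing the rate by the charge of starting material, so that charge cancels and the rate constant times [partner] remains, a pseudo-first-order constant while the partner is in excess. Now divide the flask's fractional rate by the zeta run's, at equal conversion. The rate constant and time both drop out, leaving the partner gain, the ratio of the two [partner] charges: 30.0 mM over 15.0 mM, or 2.00.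

So I multiply the zeta reading at 3.00 h by the gain and expect 9.00 % in the flask, give or take 0.6 percentage points. One run cannot prove the assumed order.

The forecast says 8.5 %, 25 %, 42 % and 54 %, on the view that the flask's partner “doubles the fractional rate”. Its first value stands lower than mine, by 0.5 points.

The flask gives 8.12 %, 20.3 %, 30.2 % and 35.7 %, so its last value lies 18 points below the forecast. At 30.0 h the flask holds side product A at 32.6 % beside target at 35.7 %.

    starting material ⇌ intermediate A (K = 0.150, k = 0.100 h⁻¹)
    starting material + partner → target (k = 1.10 M⁻¹ h⁻¹)
    starting material → side product A (k = 0.0260 h⁻¹)
    partner + intermediate A ⇌ intermediate B (K = 60.0 M⁻¹, k = 3.60 M⁻¹ h⁻¹)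
    starting material + target → side product B (k = 0.980 M⁻¹ h⁻¹)

Here too, dividing one rate by another removes time. At the start of the flask, starting material goes to target 1.3 times as fast as to side product A. Both steps are first order in starting material, so its charge cancels, and the step to side product A has no partner in it, so dividing by the gain gives this ratio for the start of the zeta run: 0.635.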